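(The runs are simulated for an exercise.)

in all of them: free base 0.496 M
- autumn: electrophile 0.87 M; nucleophile 0.93 M; run made earlier
- noon: electrophile 1.4 M; nucleophile 0.93 M; run made earlier
- flask: electrophile 0.62 M; nucleophile 0.930 M; time 40 min

| run | time / min | electrophile / % | target / % |
|---|---|---|---|
| autumn | 5.00 | 54.1 | 30.5 |
| autumn | 10.0 | 36.2 | 41.2 |
| autumn | 15.0 | 26.2 | 49.1 |
| autumn | 20.0 | 18.7 | 54.0 |
| autumn | 25.0 | 15.4 | 56.5 |
| noon | 2.00 | 73.0 | 12.4 |
| noon | 4.00 | 54.6 | 21.2 |
| noon | 6.00 | 45.5 | 28.2 |
| noon | 12.0 | 30.9 | 36.5 |
| noon | 25.0 | 12.4 | 44.4 |

(readings scatter by 1 percentage point)

- part of the electrophile that has reacted at 40 min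
- share of the unused nucleophile that is free and not bound as protonated nucleophile, at 40 min

One mole of target, I assume, sets free one mole of acid, which the free base should take up ahead of the nucleophile. In the autumn run 66.8% of the reacted electrophile had become target at the last reading, and that share is the selectivity. At that share, the flask's charge, fully reacted, gives 0.835 moles of target per mole of free base. This ratio of target made to free base charged is the acid load: below one the base should hold, and above one the nucleophile should have to bind the excess.

Turn the settings by hand. Time first: electrophile in the autumn run fell from 26.2% to 15.4% between 15.0 min and 25.0 min, and the same fractional decay carried on to 40 min gives 93.1% reacted in that run, which I carry to the flask as my figure.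

Electrophile next: the noon run, with 1.61 times the autumn charge, had reacted 3 percentage points more at 25.0 min, against a scatter of 1 point. Its share, though, read 50.7%, lower than autumn's. So the flask, with less electrophile, should lie above 66.8%, and its load reaches one at a share of 80.0%.

Free base last: both runs held it at 0.496 M, and by hand, at fixed target, the load goes inversely with it. The load reckoned at autumn's share stays below one, so I expect a high free share of the unused nucleophile, though how much is a guess.

The forecast gave 90.5% reacted and 91% free, with an acid that “stays just below the base charge”.

The flask gives 93.1% reacted and 92.0% of the unused nucleophile free.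

    electrophile + nucleophile → acid set free + target (k = 0.00160 M⁻¹ s⁻¹)
    nucleophile + acid set free ⇌ protonated nucleophile, settled at all times (K = 25.0 M⁻¹)
    acid set free + free base ⇌ salt of the base, settled at all times (K = 1200 M⁻¹)
    2 electrophile → self-condensation product (k = 5.80 × 10⁻⁴ M⁻¹ s⁻¹)

The flask's 71.3% target at 40.0 min is an acid load of 0.891, under one, with 19% of the free base left. Now take a neighbour flask, the same but with 0.30 M of free base. The reckoned 0.835 becomes 1.38, over one. There 5.4% of the free base is left, and the free share is lower, at 73.4%.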